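**Retrosynthetic overview**

1. Last bonds: phenol O-debenzylation and hydroxyl-directed epoxidation of the C8=C9 alkene. The tertiary vanillate (C4–O) and the C6 carbinol are then cut together by an Evans–Tishchenko transform to a 4-hydroxy-6-ketone plus O-benzylvanillin, so no tertiary alcohol is ever acylated. (Daucane labels: C1 quaternary ring-fusion carbon, C4 carbinol carbon bearing isopropyl, C5 ring-fusion CH, C6 CHOH, C8/C9 epoxide carbons.)
2. The angular methyl on C1 and the trans ring fusion come from reductive opening of a cyclopropyl ketone whose CH2 was delivered to the C1=C5 alkene by the C4 hydroxyl.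
3. Seven-membered ring (formed second): (4+3) disconnection into the cross-ring 1-silyloxy diene C6=C5–C1=C10 and an isopropenyl carbene (C7–C8–C9) released from a cycloheptatriene by retro-Buchner reaction; cyclopropanation then Cope rearrangement place the methyl-bearing alkene directly at C8=C9.
4. Five-membered ring (formed first) with the C4 stereocentre: ozonolysis/aldol ring contraction of (S)-terpinen-4-ol (chiral pool); all other stereocentres are relayed from C4.

Assumption: (S)-(+)-terpinen-4-ol is taken as the commercially available single enantiomer (enriched material would first be upgraded by preparative chiral chromatography).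
Naming note: compound names use azulene locants (C3 = daucane C4, C3a = C5, C4 = C6, C6 = C8, C7 = C9, C8a = C1); the discussion uses the daucane labels.

Step 1
Reactants: 1 (S)-(+)-terpinen-4-ol
Product: 3 (3S)-3-hydroxy-6-oxo-3-(propan-2-yl)heptanal, via ozonide 2 (not isolated)
Conditions: O3, CH2Cl2, −78 °C; then PPh3, −78 °C → rt
Reagents that add atoms: ozone, [O-][O+]=O
Why: Criegee ozonolysis cleaves the only C=C to a methyl ketone and an aldehyde after reduction of the ozonide, leaving the tertiary carbinol stereocentre (future C4) untouched.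

Step 2
Reactants: 3 (3S)-3-hydroxy-6-oxo-3-(propan-2-yl)heptanal
Product: 4 (5R)-5-hydroxy-2-methyl-5-(propan-2-yl)cyclopent-1-ene-1-carbaldehyde
Conditions: piperidine (0.2 equiv), AcOH (0.2 equiv), toluene, 4 Å sieves, 40 °C
Reagents that add atoms: none
Why: Amine-catalysed intramolecular aldol condensation, in which the aldehyde α-carbon attacks the methyl ketone (five-membered ring closure) and water is lost, contracts the terpene ring to the cyclopentenecarbaldehyde without touching the carbinol centre.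

Step 3
Reactants: 4 (5R)-5-hydroxy-2-methyl-5-(propan-2-yl)cyclopent-1-ene-1-carbaldehyde
Product: 6 triethyl({(Z)-[(2R)-5-methylidene-2-(propan-2-yl)-2-[(trimethylsilyl)oxy]cyclopentylidene]methyl}oxy)silane, via trimethylsilyl ether 5 (not isolated)
Conditions: 1-(trimethylsilyl)imidazole, CH2Cl2, rt; then Et3N, Et3SiOTf, −78 → 0 °C
Reagents that add atoms: 1-(trimethylsilyl)imidazole, C[Si](C)(C)n1ccnc1; triethylsilyl trifluoromethanesulfonate, CC[Si](CC)(CC)OS(=O)(=O)C(F)(F)F
Why: After silylation of the tertiary alcohol, soft enolisation of the enal removes a proton from the methyl group cis to the formyl group and gives the cross-ring silyl dienol ether (silyl dienol ether formation), creating no stereocentre, and the enol ether geometry is erased later at step 8.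

Step 4
Reactants: 7 tropylium tetrafluoroborate; 8 isopropenylmagnesium bromide
Product: 9 7-(prop-1-en-2-yl)cyclohepta-1,3,5-triene
Conditions: THF, −78 °C → rt
Reagents that add atoms: none
Why: Grignard addition to the tropylium cation gives the 7-alkenylcycloheptatriene that serves as the retro-Buchner source of the isopropenyl carbene, and no stereocentre is formed.

Step 5
Reactants: 6 triethyl({(Z)-[(2R)-5-methylidene-2-(propan-2-yl)-2-[(trimethylsilyl)oxy]cyclopentylidene]methyl}oxy)silane; 9 7-(prop-1-en-2-yl)cyclohepta-1,3,5-triene (2 equiv)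
Product: 12 (3R)-6-methyl-3-(propan-2-yl)-4-[(triethylsilyl)oxy]-1,2,3,4,5,8-hexahydroazulen-3-ol (both epimers at the silyloxy carbon), via cis-divinylcyclopropane 10 (not isolated), via bis-silyl cycloheptadiene 11 (not isolated)
Conditions: Rh2(O2CCF3)4 (5 mol%), ClCH2CH2Cl, 40 °C then 80 °C; then K2CO3 (cat.), MeOH, 0 °C
Reagents that add atoms: none
Why: Formal (4+3) cycloaddition in which retro-Buchner release of the non-acceptor vinyl carbene from 9 (benzene is lost), cyclopropanation of the nucleophilic terminal methylidene of the diene and divinylcyclopropane Cope rearrangement build the seven-membered ring with the methyl-bearing alkene already at C8=C9, the only new stereocentre (the silyloxy carbon C6) being oxidised later, after which methanolysis frees the tertiary alcohol selectively.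

Step 6
Reactants: 12 (3R)-6-methyl-3-(propan-2-yl)-4-[(triethylsilyl)oxy]-1,2,3,4,5,8-hexahydroazulen-3-ol
Product: 13 (3R,3aR,8aR)-6-methyl-3-(propan-2-yl)-4-[(triethylsilyl)oxy]-1,2,3,4,5,8-hexahydro-3a,8a-methanoazulen-3-ol (cyclopropane CH2 cis to the 3-OH; both epimers at the silyloxy carbon)
Conditions: Et2Zn (2 equiv), CH2I2 (1 equiv), CH2Cl2, −10 → 0 °C
Reagents that add atoms: diiodomethane, ICI
Why: Hydroxyl-directed Simmons–Smith cyclopropanation (Furukawa variant), in which the zinc alkoxide of the allylic tertiary alcohol delivers CH2 to its own face of the tetrasubstituted ring-fusion alkene and so fixes the future quaternary C1 with its carbon substituent cis to the C4 oxygen, while the undirected trisubstituted alkene reacts far more slowly.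

Step 7
Reactants: 13 (3R,3aR,8aR)-6-methyl-3-(propan-2-yl)-4-[(triethylsilyl)oxy]-1,2,3,4,5,8-hexahydro-3a,8a-methanoazulen-3-ol
Product: 14 (3R,3aR,8aR)-6-methyl-3-(propan-2-yl)-1,2,3,4,5,8-hexahydro-3a,8a-methanoazulene-3,4-diol (both epimers at C4 of the name)
Conditions: Bu4NF, THF, 0 °C → rt
Reagents that add atoms: none
Why: Fluoride cleavage of the secondary triethylsilyl ether (desilylation) under non-acidic conditions that spare the cyclopropyl carbinol, with no change at any stereocentre.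

Step 8
Reactants: 14 (3R,3aR,8aR)-6-methyl-3-(propan-2-yl)-1,2,3,4,5,8-hexahydro-3a,8a-methanoazulene-3,4-diol
Product: 15 (3R,3aS,8aR)-3-hydroxy-6-methyl-3-(propan-2-yl)-2,3,5,8-tetrahydro-1H-3a,8a-methanoazulen-4-one
Conditions: (n-Pr4N)RuO4 (5 mol%), N-methylmorpholine N-oxide, 4 Å sieves, CH2Cl2, rt
Reagents that add atoms: none
Why: Ley–Griffith oxidation converts only the secondary carbinol (the tertiary one cannot react) into the cyclopropyl ketone under neutral conditions that leave the β,γ-alkene in place, and both carbinol epimers converge on one ketone.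

Step 9
Reactants: 15 (3R,3aS,8aR)-3-hydroxy-6-methyl-3-(propan-2-yl)-2,3,5,8-tetrahydro-1H-3a,8a-methanoazulen-4-one
Product: 17 (3R,3aR,8aR)-3-hydroxy-6,8a-dimethyl-3-(propan-2-yl)-2,3,3a,5,8,8a-hexahydroazulen-4(1H)-one, via lithium enolate 16 (not isolated)
Conditions: Li, NH3(l)/THF, −78 °C; then solid NH4Cl, −78 °C
Reagents that add atoms: none
Why: Dissolving-metal reductive cleavage of a cyclopropyl ketone breaks the exocyclic C5–CH2 bond that overlaps with the carbonyl π-system, so the CH2 becomes the angular methyl on C1 with the configuration set in step 6, and the enolate is protonated at C5 anti to that methyl to give the trans ring fusion, which is also the thermodynamically preferred epimer (C6 trans to isopropyl).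

Step 10
Reactants: 17 (3R,3aR,8aR)-3-hydroxy-6,8a-dimethyl-3-(propan-2-yl)-2,3,3a,5,8,8a-hexahydroazulen-4(1H)-one; 18 4-(benzyloxy)-3-methoxybenzaldehyde (4 equiv)
Product: 20 (3R,3aS,4S,8aR)-4-hydroxy-6,8a-dimethyl-3-(propan-2-yl)-1,2,3,3a,4,5,8,8a-octahydroazulen-3-yl 4-(benzyloxy)-3-methoxybenzoate, via samarium-bound hemiacetal 19 (not isolated)
Conditions: SmI2 (0.3 equiv) premixed with 18 in THF at rt (forms the samarium pinacolate catalyst), then 17, −10 °C; cold aq. NaHCO3 quench
Reagents that add atoms: none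
Why: Proposed new method: an Evans–Tishchenko reduction run on a tertiary carbinol, in which the trivalent samarium alkoxide of the C4 hydroxyl adds to the aryl aldehyde and the resulting hemiacetal C–H is transferred through a six-membered chair to the β face of the C6 ketone (the face on which the C4 oxygen sits), so that the aldehyde ends as the tertiary aroyl ester and C6 as the free α-carbinol (1,3-anti), the catalyst being the trivalent samarium pinacolate that SmI2 makes by reductive coupling of a small part of 18 (released as the pinacol at the quench), and the closest known reaction type being the SmI2-catalysed Evans–Tishchenko reduction of secondary β-hydroxy ketones with aldehydes.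

Step 11
Reactants: 20 (3R,3aS,4S,8aR)-4-hydroxy-6,8a-dimethyl-3-(propan-2-yl)-1,2,3,3a,4,5,8,8a-octahydroazulen-3-yl 4-(benzyloxy)-3-methoxybenzoate
Product: 21 (3R,3aS,4S,6R,7S,8aR)-6,7-epoxy-4-hydroxy-6,8a-dimethyl-3-(propan-2-yl)decahydroazulen-3-yl 4-(benzyloxy)-3-methoxybenzoate
Conditions: VO(acac)2 (5 mol%), t-BuOOH, CH2Cl2, 0 °C → rt
Reagents that add atoms: tert-butyl hydroperoxide, CC(C)(C)OO
Why: Hydroxyl-directed vanadium-catalysed epoxidation, in which the homoallylic C6 hydroxyl delivers the peroxide oxygen to the alkene face it occupies (α), which is also the face opposite the angular methyl, setting C8 and C9.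

Step 12
Reactants: 21 (3R,3aS,4S,6R,7S,8aR)-6,7-epoxy-4-hydroxy-6,8a-dimethyl-3-(propan-2-yl)decahydroazulen-3-yl 4-(benzyloxy)-3-methoxybenzoate
Product: 22 (3R,3aS,4S,6R,7S,8aR)-6,7-epoxy-4-hydroxy-6,8a-dimethyl-3-(propan-2-yl)decahydroazulen-3-yl 4-hydroxy-3-methoxybenzoate (CNP0315707.1)
Conditions: H2 (1 atm), 10% Pd/C, EtOAc, rt
Reagents that add atoms: none
Why: Neutral hydrogenolysis of the benzyl aryl ether frees the phenol without base or acid, so the non-benzylic trisubstituted epoxide survives and the tertiary ester does not shift to the neighbouring secondary hydroxyl.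

**Compound list**

1 | (S)-(+)-terpinen-4-ol = (1S)-4-methyl-1-(propan-2-yl)cyclohex-3-en-1-ol | O[C@@]1(C(C)C)CCC(C)=CC1 | starting material
2 | (4S)-1-methyl-4-(propan-2-yl)-7,8,9-trioxabicyclo[4.2.1]nonan-4-ol (ozonide; bridgehead epimers) | CC12CC[C@@](O)(C(C)C)CC(OO1)O2 | intermediate
3 | (3S)-3-hydroxy-6-oxo-3-(propan-2-yl)heptanal | CC(=O)CC[C@@](O)(C(C)C)CC=O | intermediate
4 | (5R)-5-hydroxy-2-methyl-5-(propan-2-yl)cyclopent-1-ene-1-carbaldehyde | O[C@@]1(C(C)C)CCC(C)=C1C=O | intermediate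
5 | (5R)-2-methyl-5-(propan-2-yl)-5-[(trimethylsilyl)oxy]cyclopent-1-ene-1-carbaldehyde | C[Si](C)(C)O[C@@]1(C(C)C)CCC(C)=C1C=O | intermediate
6 | triethyl({(Z)-[(2R)-5-methylidene-2-(propan-2-yl)-2-[(trimethylsilyl)oxy]cyclopentylidene]methyl}oxy)silane | C[Si](C)(C)O[C@@]1(C(C)C)CCC(=C)/C1=C/O[Si](CC)(CC)CC | intermediate
7 | tropylium tetrafluoroborate | [CH+]1C=CC=CC=C1.F[B-](F)(F)F | starting material
8 | isopropenylmagnesium bromide | CC(=C)[Mg]Br | starting material
9 | 7-(prop-1-en-2-yl)cyclohepta-1,3,5-triene | CC(=C)C1C=CC=CC=C1 | intermediate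
10 | triethyl({(Z)-[(5R)-1-(prop-1-en-2-yl)-5-(propan-2-yl)-5-[(trimethylsilyl)oxy]spiro[2.4]heptan-4-ylidene]methyl}oxy)silane (isopropenyl cis to the ylidene carbon; both cis diastereomers) | C[Si](C)(C)O[C@@]1(C(C)C)CCC2(CC2C(C)=C)/C1=C/O[Si](CC)(CC)CC | intermediate
11 | (3R)-6-methyl-3-(propan-2-yl)-4-[(triethylsilyl)oxy]-3-[(trimethylsilyl)oxy]-1,2,3,4,5,8-hexahydroazulene (both epimers at C4 of the name) | C[Si](C)(C)O[C@@]1(C(C)C)CCC2=C1C(O[Si](CC)(CC)CC)CC(C)=CC2 | intermediate
12 | (3R)-6-methyl-3-(propan-2-yl)-4-[(triethylsilyl)oxy]-1,2,3,4,5,8-hexahydroazulen-3-ol (both epimers at C4 of the name) | O[C@@]1(C(C)C)CCC2=C1C(O[Si](CC)(CC)CC)CC(C)=CC2 | intermediate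
13 | (3R,3aR,8aR)-6-methyl-3-(propan-2-yl)-4-[(triethylsilyl)oxy]-1,2,3,4,5,8-hexahydro-3a,8a-methanoazulen-3-ol (both epimers at C4 of the name) | O[C@@]1(C(C)C)CC[C@]2(C3)CC=C(C)CC(O[Si](CC)(CC)CC)[C@]123 | intermediate
14 | (3R,3aR,8aR)-6-methyl-3-(propan-2-yl)-1,2,3,4,5,8-hexahydro-3a,8a-methanoazulene-3,4-diol (both epimers at C4 of the name) | O[C@@]1(C(C)C)CC[C@]2(C3)CC=C(C)CC(O)[C@]123 | intermediate
15 | (3R,3aS,8aR)-3-hydroxy-6-methyl-3-(propan-2-yl)-2,3,5,8-tetrahydro-1H-3a,8a-methanoazulen-4-one | O[C@@]1(C(C)C)CC[C@]2(C3)CC=C(C)CC(=O)[C@]123 | intermediate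
16 | lithium (3R,8aR)-3-hydroxy-6,8a-dimethyl-3-(propan-2-yl)-1,2,3,5,8,8a-hexahydroazulen-4-olate | O[C@@]1(C(C)C)CC[C@]2(C)CC=C(C)CC(O[Li])=C12 | intermediate
17 | (3R,3aR,8aR)-3-hydroxy-6,8a-dimethyl-3-(propan-2-yl)-2,3,3a,5,8,8a-hexahydroazulen-4(1H)-one | O[C@@]1(C(C)C)CC[C@]2(C)CC=C(C)CC(=O)[C@H]21 | intermediate
18 | 4-(benzyloxy)-3-methoxybenzaldehyde | COc1cc(C=O)ccc1OCc1ccccc1 | starting material
19 | hemiacetal of 17 (tertiary oxygen) and 18, drawn metal-free | COc1cc(C(O)O[C@@]2(C(C)C)CC[C@]3(C)CC=C(C)CC(=O)[C@H]32)ccc1OCc1ccccc1 | intermediate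
20 | (3R,3aS,4S,8aR)-4-hydroxy-6,8a-dimethyl-3-(propan-2-yl)-1,2,3,3a,4,5,8,8a-octahydroazulen-3-yl 4-(benzyloxy)-3-methoxybenzoate | COc1cc(C(=O)O[C@@]2(C(C)C)CC[C@]3(C)CC=C(C)C[C@H](O)[C@H]32)ccc1OCc1ccccc1 | intermediate
21 | (3R,3aS,4S,6R,7S,8aR)-6,7-epoxy-4-hydroxy-6,8a-dimethyl-3-(propan-2-yl)decahydroazulen-3-yl 4-(benzyloxy)-3-methoxybenzoate | COc1cc(C(=O)O[C@@]2(C(C)C)CC[C@]3(C)C[C@@H]4O[C@]4(C)C[C@H](O)[C@H]32)ccc1OCc1ccccc1 | intermediate
22 | (3R,3aS,4S,6R,7S,8aR)-6,7-epoxy-4-hydroxy-6,8a-dimethyl-3-(propan-2-yl)decahydroazulen-3-yl 4-hydroxy-3-methoxybenzoate | COc1cc(C(=O)O[C@@]2(C(C)C)CC[C@]3(C)C[C@@H]4O[C@]4(C)C[C@H](O)[C@H]32)ccc1O | target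

**Step count and risks**

Total step count: 12 (11 on the main line plus step 4 for reagent 9). Longest linear sequence: 11 steps (1 → 22 through steps 1–3 and 5–12).

Risk 1 (step 5, the carbene (4+3)). The carbene may attack the enol ether alkene of 6 instead of the methylidene, or the cyclopropane may form trans and not rearrange. The fallback sets out from 6 and comes back at 12. N-Bromosuccinimide in THF at −78 °C brominates the γ-carbon of the dienol ether to give (5R)-2-(bromomethyl)-5-(propan-2-yl)-5-[(trimethylsilyl)oxy]cyclopent-1-ene-1-carbaldehyde F1. Stille coupling with tributyl(vinyl)stannane (Pd2(dba)3, AsPh3) then gives (5R)-2-(prop-2-en-1-yl)-5-(propan-2-yl)-5-[(trimethylsilyl)oxy]cyclopent-1-ene-1-carbaldehyde F2. CH2=C(CH3)CH2MgCl adds to the aldehyde to give 3-methyl-1-[(5R)-2-(prop-2-en-1-yl)-5-(propan-2-yl)-5-[(trimethylsilyl)oxy]cyclopent-1-en-1-yl]but-3-en-1-ol F3, and Et3SiCl/imidazole converts this into triethyl({3-methyl-1-[(5R)-2-(prop-2-en-1-yl)-5-(propan-2-yl)-5-[(trimethylsilyl)oxy]cyclopent-1-en-1-yl]but-3-en-1-yl}oxy)silane F4. Ring-closing metathesis with the second-generation Grubbs catalyst closes the seven-membered ring to 11, and the K2CO3/MeOH treatment of step 5 then gives 12.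

Risk 2 (step 9, reductive opening). The wrong cyclopropane bond may break, the ketone may over-reduce, or C5 may be protonated from the wrong face. The fallback replaces steps 6–9 by a conjugate addition; it sets out from 12 and comes back at 17. Bu4NF gives (3R)-6-methyl-3-(propan-2-yl)-1,2,3,4,5,8-hexahydroazulene-3,4-diol F5, and MnO2 oxidises its allylic secondary alcohol to (3R)-3-hydroxy-6-methyl-3-(propan-2-yl)-2,3,5,8-tetrahydroazulen-4(1H)-one F6. Me2CuLi/BF3·OEt2 at −78 °C then adds methyl to C1 on the face of the lithium alkoxide (anti to isopropyl), and a cold NH4Cl quench gives 17.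

Risk 3 (step 10, Evans–Tishchenko on a tertiary carbinol). Hemiacetal formation at the hindered oxygen may be slow, the β-hydroxy ketone may undergo retro-aldol cleavage, and the product can suffer 1,3-acyl shift to the secondary hydroxyl. The fallback sets out from 17 and comes back at 20. Me4NBH(OAc)3 in AcOH/MeCN at −20 °C (hydroxyl-directed anti reduction) gives jaeschkeanadiol, (3R,3aS,4S,8aR)-6,8a-dimethyl-3-(propan-2-yl)-1,2,3,3a,4,5,8,8a-octahydroazulene-3,4-diol F7. Et3SiCl/imidazole silylates only the secondary hydroxyl to give (3R,3aS,4S,8aR)-6,8a-dimethyl-3-(propan-2-yl)-4-[(triethylsilyl)oxy]-1,2,3,3a,4,5,8,8a-octahydroazulen-3-ol F8. KN(SiMe3)2 followed by 4-(benzyloxy)-3-methoxybenzoyl chloride at −78 °C acylates the tertiary alkoxide to give (3R,3aS,4S,8aR)-6,8a-dimethyl-3-(propan-2-yl)-4-[(triethylsilyl)oxy]-1,2,3,3a,4,5,8,8a-octahydroazulen-3-yl 4-(benzyloxy)-3-methoxybenzoate F9, and HF·pyridine in THF at 0 °C removes the silyl group to give 20.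

**Further compounds**

F1 | step 5 | (5R)-2-(bromomethyl)-5-(propan-2-yl)-5-[(trimethylsilyl)oxy]cyclopent-1-ene-1-carbaldehyde | C[Si](C)(C)O[C@@]1(C(C)C)CCC(CBr)=C1C=O
F2 | step 5 | (5R)-2-(prop-2-en-1-yl)-5-(propan-2-yl)-5-[(trimethylsilyl)oxy]cyclopent-1-ene-1-carbaldehyde | C[Si](C)(C)O[C@@]1(C(C)C)CCC(CC=C)=C1C=O
F3 | step 5 | 3-methyl-1-[(5R)-2-(prop-2-en-1-yl)-5-(propan-2-yl)-5-[(trimethylsilyl)oxy]cyclopent-1-en-1-yl]but-3-en-1-ol (both carbinol epimers) | C[Si](C)(C)O[C@@]1(C(C)C)CCC(CC=C)=C1C(O)CC(C)=C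
F4 | step 5 | triethyl({3-methyl-1-[(5R)-2-(prop-2-en-1-yl)-5-(propan-2-yl)-5-[(trimethylsilyl)oxy]cyclopent-1-en-1-yl]but-3-en-1-yl}oxy)silane (both epimers) | C[Si](C)(C)O[C@@]1(C(C)C)CCC(CC=C)=C1C(O[Si](CC)(CC)CC)CC(C)=C
F5 | step 9 | (3R)-6-methyl-3-(propan-2-yl)-1,2,3,4,5,8-hexahydroazulene-3,4-diol (both epimers at C4 of the name) | O[C@@]1(C(C)C)CCC2=C1C(O)CC(C)=CC2
F6 | step 9 | (3R)-3-hydroxy-6-methyl-3-(propan-2-yl)-2,3,5,8-tetrahydroazulen-4(1H)-one | O[C@@]1(C(C)C)CCC2=C1C(=O)CC(C)=CC2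
F7 | step 10 | (3R,3aS,4S,8aR)-6,8a-dimethyl-3-(propan-2-yl)-1,2,3,3a,4,5,8,8a-octahydroazulene-3,4-diol | O[C@@]1(C(C)C)CC[C@]2(C)CC=C(C)C[C@H](O)[C@H]21
F8 | step 10 | (3R,3aS,4S,8aR)-6,8a-dimethyl-3-(propan-2-yl)-4-[(triethylsilyl)oxy]-1,2,3,3a,4,5,8,8a-octahydroazulen-3-ol | O[C@@]1(C(C)C)CC[C@]2(C)CC=C(C)C[C@H](O[Si](CC)(CC)CC)[C@H]21
F9 | step 10 | (3R,3aS,4S,8aR)-6,8a-dimethyl-3-(propan-2-yl)-4-[(triethylsilyl)oxy]-1,2,3,3a,4,5,8,8a-octahydroazulen-3-yl 4-(benzyloxy)-3-methoxybenzoate | COc1cc(C(=O)O[C@@]2(C(C)C)CC[C@]3(C)CC=C(C)C[C@H](O[Si](CC)(CC)CC)[C@H]32)ccc1OCc1ccccc1
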